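**In the vessel.** The closed, stirred vessel holds J at 0.25 M with solid D at 0.375 M, and on the list of suspects J passes through E to the products Q and Z.

| flask | J | D | remark | time |
|---|---|---|---|---|
| north | 0.25 M | 0.52 M | run made earlier |  |
| south | 0.25 M | 0.83 M | run made earlier |  |
| flask | 0.25 M | 0.375 M |  | 20 min |

| run | time / min | Q / % | Z / % |
|---|---|---|---|
| north | 1.50 | 7.5 | 2.8 |
| north | 2.50 | 15.7 | 5.5 |
| north | 4.00 | 27.9 | 10.1 |
| north | 8.00 | 56.3 | 20.6 |
| north | 12.0 | 66.0 | 22.5 |
| north | 20.0 | 66.7 | 22.2 |
| south | 3.00 | 18.9 | 7.4 |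
| south | 6.00 | 44.3 | 15.3 |
| south | 10.0 | 65.4 | 22.1 |
| south | 12.0 | 67.2 | 22.2 |
| south | 15.0 | 67.3 | 22.5 |
| south | 20.0 | 65.9 | 22.2 |

(standard deviation of a reading: 0.5 percentage points)

- as a solid, counted per litre of solution: D
- the numbers in the tables scatter by 0.5 percentage points (one standard deviation)
- on the list of suspects stand: J + X -> E + L; D <-> X; E <-> Z; E <-> Q; Q -> G
- at the start none of D is in solution

- share of Q in Q plus Z at 50 s
- share of Q in Q plus Z at 4.0 min
- share of Q in Q plus Z at 20 min
- which of Q and Z there is more of at 20 min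

**The number.** The north run at 20.0 min reads 0.478 for Λ, the common logarithm of Q over Z, a selectivity factor counted in powers of ten, and the south run reads 0.473.

**On arrival.** This reckoning carries Λ to the flask, where undoing the logarithm puts the share of Q in Q plus Z at 75.0 % by 20 min, with Q ahead since Λ is positive. The north reading at 4.00 min gives Λ 0.441, so 73.4 % is taken for both 50 s and 4.0 min.

**Hands off.** The charge of D is left as it is: the north run at 0.52 M and the south run at 0.83 M differ in Λ by 0.00500, with each reading scattering by 0.5 percentage points, and the flask is charged with 1.50 of D per J.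

**The forecast.** The forecast gave 73.5 %, 73.8 % and 75 %, with Q ahead, saying “kinetic and equilibrium selectivity nearly coincide”; at 4.0 min this reckoning stands 0.4 points below it.

**The result.** The flask gives 73.8 %, 74.1 % and 75.1 %, with Q ahead at 66.3 % against 22.0 %. The low solubility of X makes no difference to the share at 20 min. Those two amounts put Λ at 0.479, beside the 0.478 read in the north run.

    J + X → E + L (k = 1.50 M⁻¹ s⁻¹)
    D ⇌ X, rate k2*(cs2 - [X]) while solid is left; crystals form when [X] > cs2 (solubility = 33.0 mM, k = 0.0170 s⁻¹)
    E ⇌ Z (K = 2.10, k = 0.00640 s⁻¹)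
    E ⇌ Q (K = 6.40, k = 0.0180 s⁻¹)
    Q → G (k = 2.10 × 10⁻⁵ s⁻¹)

**Second flask.** For the neighbour flask with J at 1.0 M, Λ of 0.478 gives a share of Q in Q plus Z of 75.0 % at 20 min; computed, the share in that flask is 75.0 %, with D down to 0 % of its charge and 62.5 % of J remaining.

The earlier runs and the new flask come from a simulation with made-up constants; scatter was added.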